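**Plan**
1. Ring numbering used here: C1 = C(OH)CH3, C2 = CH bearing the side chain, C3 = quaternary C, C4 = CHBr, C5 and C6 = CH2. Retrosynthesis: C4–Br ⇒ axial C4–OH (inversion) ⇒ C4=O; the C3–homoprenyl bond ⇒ enolate alkylation; the ring is then cut at C1–C2 and C5–C6 in a Diels–Alder sense.
2. Enabling feature: the oxygenated C1 and the heteroatom-bearing C4 are 1,4 in the six-membered ring and the carbon branches sit on C2/C3. With C3=C4 written as a silyl enol ether, the ring is the "para/ortho" adduct of a 2-silyloxy-1,3-diene (C5=C4–C3=C2) and a 1-oxy-1-substituted ethene (C6=C1).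
3. Forward: (S)-linalool → side-chain aldehyde → (E)-enone → silyloxy diene. L-Lactic acid → 2-tert-butyl-5-methylene-1,3-dioxolan-4-one; its CH3, C–O and CO2H carbons become C6, C1 (with its oxygen) and the C1 methyl. The cycloaddition forms the only ring; then lactone C=O → CH3, homoprenylation at C3, C4=O → OH → Br, desilylation.
4. Stereochemistry: the side-chain carbinol comes from (S)-linalool; C1 and C2 from the exo cycloaddition anti to the acetal tert-butyl group (acetal centre relayed from L-lactic acid); C3 from alkylation anti to the C2 chain; C4 from equatorial hydride attack followed by SN2 inversion.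

Key step: step 7

Assumption: (S)-(+)-linalool is taken as purchasable in high enantiomeric purity; any (R)-antipode would appear after step 7 as a ring diastereomer to be removed by chromatography.

**Step 1**
Reactants: 1 (S)-lactic acid; 2 pivalaldehyde
Product: 3 (2S,5S)-2-tert-butyl-5-methyl-1,3-dioxolan-4-one
Conditions: p-TsOH·H2O (cat.), H2SO4 (cat.), pentane, reflux with azeotropic removal of water; crystallisation at −78 °C
Reagents that add atoms: none
Why: Acid-catalysed acetalisation of the α-hydroxy acid (dioxolanone formation) should give mainly the cis acetal, the new acetal centre being set by the lactic acid stereocentre under thermodynamic control, and crystallisation should remove the trans isomer.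

**Step 2**
Reactants: 3 (2S,5S)-2-tert-butyl-5-methyl-1,3-dioxolan-4-one
Product: 5 (2S)-2-tert-butyl-5-methylidene-1,3-dioxolan-4-one, via bromolactone 4 (not isolated)
Conditions: NBS, AIBN (cat.), CCl4, reflux; filtration; then DBU, Et2O, 0 °C to rt
Reagents that add atoms: none
Why: Wohl–Ziegler-type radical bromination at the captodative C–H and E2 loss of HBr toward the methyl group should give the exocyclic methylene lactone, in which the acetal carbon is the only stereocentre left (self-regeneration of stereocentres).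

**Step 3**
Reactants: 6 (S)-linalool
Product: 7 triethyl{[(3S)-3,7-dimethylocta-1,6-dien-3-yl]oxy}silane
Conditions: Et3SiOTf, 2,6-lutidine, CH2Cl2, −78 to 0 °C
Reagents that add atoms: triethylsilyl trifluoromethanesulfonate CC[Si](CC)(CC)OS(=O)(=O)C(F)(F)F
Why: Silyl triflate silylation of the tertiary allylic alcohol, which prevents lactol formation and oxa-Michael closure in steps 4 to 6.

**Step 4**
Reactants: 7 triethyl{[(3S)-3,7-dimethylocta-1,6-dien-3-yl]oxy}silane
Product: 9 (4S)-4-methyl-4-(triethylsilyloxy)hex-5-enal, via secondary ozonide 8 (not isolated)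
Conditions: O3 (1.0 equiv, Sudan Red 7B end-point), CH2Cl2, −78 °C; then Me2S, −78 °C to rt
Reagents that add atoms: ozone [O-][O+]=O
Why: Chemoselective ozonolysis with reductive work-up, since the electron-rich trisubstituted alkene should react far faster than the vinyl group next to the silyloxy carbon.

**Step 5**
Reactants: 9 (4S)-4-methyl-4-(triethylsilyloxy)hex-5-enal; 10 3-(triphenylphosphoranylidene)butan-2-one
Product: 11 (3E,7S)-3,7-dimethyl-7-(triethylsilyloxy)nona-3,8-dien-2-one
Conditions: toluene, 90 °C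
Reagents that add atoms: none
Why: Wittig olefination with a stabilised α-methyl acyl ylide, which should give the trisubstituted (E)-enone.

**Step 6**
Reactants: 11 (3E,7S)-3,7-dimethyl-7-(triethylsilyloxy)nona-3,8-dien-2-one
Product: 13 (3E,7S)-3,7-dimethyl-2,7-bis(triethylsilyloxy)nona-1,3,8-triene, via lithium dienolate 12 (not isolated)
Conditions: LiN(i-Pr)2, THF, −78 °C; then Et3SiCl, −78 to 0 °C
Reagents that add atoms: chlorotriethylsilane CC[Si](Cl)(CC)CC
Why: Kinetic deprotonation of the methyl ketone at CH3 (cross-conjugated dienolate) and O-silylation should give the 2-silyloxy diene with the (E)-alkene unchanged.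

**Step 7**
Reactants: 13 (3E,7S)-3,7-dimethyl-2,7-bis(triethylsilyloxy)nona-1,3,8-triene; 5 (2S)-2-tert-butyl-5-methylidene-1,3-dioxolan-4-one
Product: 14 (2S,5R,6S)-2-tert-butyl-7-methyl-6-[(3S)-3-methyl-3-(triethylsilyloxy)pent-4-en-1-yl]-8-(triethylsilyloxy)-1,3-dioxaspiro[4.5]dec-7-en-4-one
Conditions: toluene, BHT (cat.), 90 °C, sealed vessel
Reagents that add atoms: none
Why: Concerted, asynchronous normal-demand [4+2] cycloaddition in which the silyloxy-activated CH2 terminus of the s-cis diene bonds to the exocyclic CH2 of the captodative dienophile and the chain-bearing diene terminus bonds to its oxygenated carbon. The closest known reaction type is the thermal Diels–Alder reaction of 2-tert-butyl-5-methylene-1,3-dioxolan-4-one with open-chain dienes, and of 2-silyloxydienes with acrylates. The only carbocycle closes by intermolecular [4+2] cycloaddition, suprafacial on both partners, and the "para" preference of the 2-silyloxy group and the "ortho" preference of the terminal alkyl group call for the same orientation. The spiro carbinol carbon is set by approach of the diene to the dienophile face opposite the tert-butyl group of the (S)-acetal; the neighbouring CH is set by the (E) geometry of the diene together with the exo mode (lactone carbonyl away from the diene, ring oxygen under it), which places the side chain cis to the ring oxygen. The step needs exo and π-facial selectivity, which the rigid s-cis α-methylene lactone and the acetal substituent should secure, while the silyl-protected remote carbinol is a spectator. The adduct keeps the ring ketone as a regiodefined enol ether whose β-carbon is the future quaternary centre.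

**Step 8**
Reactants: 14 (2S,5R,6S)-2-tert-butyl-7-methyl-6-[(3S)-3-methyl-3-(triethylsilyloxy)pent-4-en-1-yl]-8-(triethylsilyloxy)-1,3-dioxaspiro[4.5]dec-7-en-4-one
Product: 15 (1R,2S)-1-(hydroxymethyl)-3-methyl-2-[(3S)-3-methyl-3-(triethylsilyloxy)pent-4-en-1-yl]-4-(triethylsilyloxy)cyclohex-3-en-1-ol
Conditions: LiAlH4, THF, 0 °C; aq. KNaC4H4O6 work-up
Reagents that add atoms: none
Why: Hydride reduction of the acetal-lactone should release the tertiary and the primary alcohol (the pivalaldehyde unit leaves as neopentyl alcohol) without touching the carbinol configuration, the silyl ethers or the enol ether.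

**Step 9**
Reactants: 15 (1R,2S)-1-(hydroxymethyl)-3-methyl-2-[(3S)-3-methyl-3-(triethylsilyloxy)pent-4-en-1-yl]-4-(triethylsilyloxy)cyclohex-3-en-1-ol
Product: 16 [(1R,2S)-1-hydroxy-3-methyl-2-[(3S)-3-methyl-3-(triethylsilyloxy)pent-4-en-1-yl]-4-(triethylsilyloxy)cyclohex-3-en-1-yl]methyl 4-methylbenzenesulfonate
Conditions: TsCl, Et3N, DMAP (cat.), CH2Cl2, 0 °C
Reagents that add atoms: 4-methylbenzenesulfonyl chloride Cc1ccc(cc1)S(Cl)(=O)=O
Why: Selective sulfonylation of the primary hydroxyl in the presence of the tertiary one.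

**Step 10**
Reactants: 16 [(1R,2S)-1-hydroxy-3-methyl-2-[(3S)-3-methyl-3-(triethylsilyloxy)pent-4-en-1-yl]-4-(triethylsilyloxy)cyclohex-3-en-1-yl]methyl 4-methylbenzenesulfonate
Product: 18 (1R,2S)-1,3-dimethyl-2-[(3S)-3-methyl-3-(triethylsilyloxy)pent-4-en-1-yl]-4-(triethylsilyloxy)cyclohex-3-en-1-ol, via spiro-epoxide 17 (not isolated)
Conditions: LiBHEt3 (3 equiv), THF, 0 °C to rt
Reagents that add atoms: none
Why: The tertiary alkoxide should close the spiro-epoxide by displacing the primary tosylate and hydride should open it at the CH2 group (SN2 epoxide reduction), so the former lactone carbon becomes the methyl group while the C–O stereocentre is untouched.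

**Step 11**
Reactants: 18 (1R,2S)-1,3-dimethyl-2-[(3S)-3-methyl-3-(triethylsilyloxy)pent-4-en-1-yl]-4-(triethylsilyloxy)cyclohex-3-en-1-ol
Product: 19 {[(1R,2S)-1,3-dimethyl-2-[(3S)-3-methyl-3-(triethylsilyloxy)pent-4-en-1-yl]-4-(triethylsilyloxy)cyclohex-3-en-1-yl]oxy}triethylsilane
Conditions: Et3SiOTf, 2,6-lutidine, CH2Cl2, −78 to 0 °C
Reagents that add atoms: triethylsilyl trifluoromethanesulfonate CC[Si](CC)(CC)OS(=O)(=O)C(F)(F)F
Why: Silyl triflate silylation of the tertiary alcohol, which masks it for step 15 and adds bulk to the ring face that already carries the side chain.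

**Step 12**
Reactants: 20 5-bromo-2-methylpent-2-ene
Product: 21 5-iodo-2-methylpent-2-ene
Conditions: NaI, acetone, reflux
Reagents that add atoms: sodium iodide [Na+].[I-]
Why: Finkelstein halide exchange driven by precipitation of NaBr, giving the more reactive alkylating agent.

**Step 13**
Reactants: 19 {[(1R,2S)-1,3-dimethyl-2-[(3S)-3-methyl-3-(triethylsilyloxy)pent-4-en-1-yl]-4-(triethylsilyloxy)cyclohex-3-en-1-yl]oxy}triethylsilane; 21 5-iodo-2-methylpent-2-ene
Product: 23 (2S,3S,4R)-2,4-dimethyl-2-(4-methylpent-3-en-1-yl)-3-[(3S)-3-methyl-3-(triethylsilyloxy)pent-4-en-1-yl]-4-(triethylsilyloxy)cyclohexan-1-one, via lithium enolate 22 (not isolated)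
Conditions: MeLi (1.05 equiv), THF, 0 °C to rt; then HMPA, 21 (excess), −78 °C to rt
Reagents that add atoms: none
Why: Methyllithium should cleave only the enol Si–O bond to release the regiodefined tetrasubstituted lithium enolate, which is C-alkylated (regiospecific enolate alkylation) on the face opposite the neighbouring side chain and silyloxy group, so the quaternary carbon is formed with its methyl cis to the side chain.

**Step 14**
Reactants: 23 (2S,3S,4R)-2,4-dimethyl-2-(4-methylpent-3-en-1-yl)-3-[(3S)-3-methyl-3-(triethylsilyloxy)pent-4-en-1-yl]-4-(triethylsilyloxy)cyclohexan-1-one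
Product: 24 (1R,2S,3S,4R)-2,4-dimethyl-2-(4-methylpent-3-en-1-yl)-3-[(3S)-3-methyl-3-(triethylsilyloxy)pent-4-en-1-yl]-4-(triethylsilyloxy)cyclohexan-1-ol
Conditions: LiBH(sec-Bu)3, THF, −78 to 0 °C
Reagents that add atoms: none
Why: The bulky trialkylborohydride should attack the ketone along the equatorial trajectory, as with 2,2-dialkylcyclohexanones, giving the axial alcohol (hydroxyl trans to the methyl of the quaternary carbon).

**Step 15**
Reactants: 24 (1R,2S,3S,4R)-2,4-dimethyl-2-(4-methylpent-3-en-1-yl)-3-[(3S)-3-methyl-3-(triethylsilyloxy)pent-4-en-1-yl]-4-(triethylsilyloxy)cyclohexan-1-ol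
Product: 25 {[(1R,2S,3S,4S)-4-bromo-1,3-dimethyl-3-(4-methylpent-3-en-1-yl)-2-[(3S)-3-methyl-3-(triethylsilyloxy)pent-4-en-1-yl]cyclohexyl]oxy}triethylsilane
Conditions: CBr4, P(n-C8H17)3, 2,6-lutidine, toluene, 60 °C
Reagents that add atoms: carbon tetrabromide BrC(Br)(Br)Br
Why: Appel reaction, in which the alkoxyphosphonium ion is displaced by bromide with inversion so that the axial alcohol becomes the equatorial bromide cis to the quaternary methyl, the base keeping HBr away from the alkenes and silyl ethers.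

**Step 16**
Reactants: 25 {[(1R,2S,3S,4S)-4-bromo-1,3-dimethyl-3-(4-methylpent-3-en-1-yl)-2-[(3S)-3-methyl-3-(triethylsilyloxy)pent-4-en-1-yl]cyclohexyl]oxy}triethylsilane
Product: 26 (1R,2S,3S,4S)-4-bromo-2-[(3S)-3-hydroxy-3-methylpent-4-en-1-yl]-1,3-dimethyl-3-(4-methylpent-3-en-1-yl)cyclohexan-1-ol
Conditions: HF·pyridine, pyridine, THF, 0 °C to rt
Reagents that add atoms: none
Why: Buffered fluoride cleavage of both tertiary triethylsilyl ethers, which should spare the equatorial bromide (no antiperiplanar hydrogen for elimination) and the tertiary allylic alcohol.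

**Compound list**
1 | (S)-lactic acid | C[C@H](O)C(=O)O | starting material
2 | pivalaldehyde (2,2-dimethylpropanal) | CC(C)(C)C=O | starting material
3 | (2S,5S)-2-tert-butyl-5-methyl-1,3-dioxolan-4-one (cis) | C[C@@H]1O[C@H](C(C)(C)C)OC1=O | intermediate
4 | (2R,5R)-5-bromo-2-tert-butyl-5-methyl-1,3-dioxolan-4-one (Br trans to tert-butyl) | C[C@]1(Br)O[C@H](C(C)(C)C)OC1=O | intermediate
5 | (2S)-2-tert-butyl-5-methylidene-1,3-dioxolan-4-one | C=C1O[C@H](C(C)(C)C)OC1=O | intermediate
6 | (S)-linalool | C=C[C@@](C)(O)CCC=C(C)C | starting material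
7 | triethyl{[(3S)-3,7-dimethylocta-1,6-dien-3-yl]oxy}silane | C=C[C@@](C)(O[Si](CC)(CC)CC)CCC=C(C)C | intermediate
8 | 3,3-dimethyl-5-[(3S)-3-methyl-3-(triethylsilyloxy)pent-4-en-1-yl]-1,2,4-trioxolane (ozonide, mixture at the ring CH) | C=C[C@@](C)(O[Si](CC)(CC)CC)CCC1OOC(C)(C)O1 | intermediate
9 | (4S)-4-methyl-4-(triethylsilyloxy)hex-5-enal | C=C[C@@](C)(O[Si](CC)(CC)CC)CCC=O | intermediate
10 | 3-(triphenylphosphoranylidene)butan-2-one | CC(=O)C(C)=P(c1ccccc1)(c1ccccc1)c1ccccc1 | starting material
11 | (3E,7S)-3,7-dimethyl-7-(triethylsilyloxy)nona-3,8-dien-2-one | C=C[C@@](C)(O[Si](CC)(CC)CC)CC/C=C(\C)C(C)=O | intermediate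
12 | lithium (3E,7S)-3,7-dimethyl-7-(triethylsilyloxy)nona-1,3,8-trien-2-olate | C=C[C@@](C)(O[Si](CC)(CC)CC)CC/C=C(\C)C(=C)[O-].[Li+] | intermediate
13 | (3E,7S)-3,7-dimethyl-2,7-bis(triethylsilyloxy)nona-1,3,8-triene | C=C[C@@](C)(O[Si](CC)(CC)CC)CC/C=C(\C)C(=C)O[Si](CC)(CC)CC | intermediate
14 | (2S,5R,6S)-2-tert-butyl-7-methyl-6-[(3S)-3-methyl-3-(triethylsilyloxy)pent-4-en-1-yl]-8-(triethylsilyloxy)-1,3-dioxaspiro[4.5]dec-7-en-4-one (side chain cis to ring oxygen, tert-butyl on the side of the ring CH2) | C=C[C@@](C)(O[Si](CC)(CC)CC)CC[C@H]1C(C)=C(O[Si](CC)(CC)CC)CC[C@@]12O[C@H](C(C)(C)C)OC2=O | intermediate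
15 | (1R,2S)-1-(hydroxymethyl)-3-methyl-2-[(3S)-3-methyl-3-(triethylsilyloxy)pent-4-en-1-yl]-4-(triethylsilyloxy)cyclohex-3-en-1-ol | C=C[C@@](C)(O[Si](CC)(CC)CC)CC[C@H]1C(C)=C(O[Si](CC)(CC)CC)CC[C@]1(O)CO | intermediate
16 | [(1R,2S)-1-hydroxy-3-methyl-2-[(3S)-3-methyl-3-(triethylsilyloxy)pent-4-en-1-yl]-4-(triethylsilyloxy)cyclohex-3-en-1-yl]methyl 4-methylbenzenesulfonate | C=C[C@@](C)(O[Si](CC)(CC)CC)CC[C@H]1C(C)=C(O[Si](CC)(CC)CC)CC[C@]1(O)COS(=O)(=O)c1ccc(C)cc1 | intermediate
17 | (3R,4S)-5-methyl-4-[(3S)-3-methyl-3-(triethylsilyloxy)pent-4-en-1-yl]-6-(triethylsilyloxy)-1-oxaspiro[2.5]oct-5-ene | C=C[C@@](C)(O[Si](CC)(CC)CC)CC[C@H]1C(C)=C(O[Si](CC)(CC)CC)CC[C@]12CO2 | intermediate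
18 | (1R,2S)-1,3-dimethyl-2-[(3S)-3-methyl-3-(triethylsilyloxy)pent-4-en-1-yl]-4-(triethylsilyloxy)cyclohex-3-en-1-ol | C=C[C@@](C)(O[Si](CC)(CC)CC)CC[C@H]1C(C)=C(O[Si](CC)(CC)CC)CC[C@@]1(C)O | intermediate
19 | {[(1R,2S)-1,3-dimethyl-2-[(3S)-3-methyl-3-(triethylsilyloxy)pent-4-en-1-yl]-4-(triethylsilyloxy)cyclohex-3-en-1-yl]oxy}triethylsilane | C=C[C@@](C)(O[Si](CC)(CC)CC)CC[C@H]1C(C)=C(O[Si](CC)(CC)CC)CC[C@@]1(C)O[Si](CC)(CC)CC | intermediate
20 | 5-bromo-2-methylpent-2-ene | CC(C)=CCCBr | starting material
21 | 5-iodo-2-methylpent-2-ene | CC(C)=CCCI | intermediate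
22 | lithium enolate of 23 (enolate double bond toward the methyl-bearing ring carbon) | C=C[C@@](C)(O[Si](CC)(CC)CC)CC[C@H]1C(C)=C([O-])CC[C@@]1(C)O[Si](CC)(CC)CC.[Li+] | intermediate
23 | (2S,3S,4R)-2,4-dimethyl-2-(4-methylpent-3-en-1-yl)-3-[(3S)-3-methyl-3-(triethylsilyloxy)pent-4-en-1-yl]-4-(triethylsilyloxy)cyclohexan-1-one | C=C[C@@](C)(O[Si](CC)(CC)CC)CC[C@H]1[C@](C)(CCC=C(C)C)C(=O)CC[C@@]1(C)O[Si](CC)(CC)CC | intermediate
24 | (1R,2S,3S,4R)-2,4-dimethyl-2-(4-methylpent-3-en-1-yl)-3-[(3S)-3-methyl-3-(triethylsilyloxy)pent-4-en-1-yl]-4-(triethylsilyloxy)cyclohexan-1-ol (axial OH) | C=C[C@@](C)(O[Si](CC)(CC)CC)CC[C@H]1[C@](C)(CCC=C(C)C)[C@H](O)CC[C@@]1(C)O[Si](CC)(CC)CC | intermediate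
25 | {[(1R,2S,3S,4S)-4-bromo-1,3-dimethyl-3-(4-methylpent-3-en-1-yl)-2-[(3S)-3-methyl-3-(triethylsilyloxy)pent-4-en-1-yl]cyclohexyl]oxy}triethylsilane | C=C[C@@](C)(O[Si](CC)(CC)CC)CC[C@H]1[C@](C)(CCC=C(C)C)[C@@H](Br)CC[C@@]1(C)O[Si](CC)(CC)CC | intermediate
26 | (1R,2S,3S,4S)-4-bromo-2-[(3S)-3-hydroxy-3-methylpent-4-en-1-yl]-1,3-dimethyl-3-(4-methylpent-3-en-1-yl)cyclohexan-1-ol | C=C[C@@](C)(O)CC[C@H]1[C@](C)(CCC=C(C)C)[C@@H](Br)CC[C@@]1(C)O | target

**Step count and risks**
Total step count: 16. Longest linear sequence: 13 steps (steps 3 to 11 and 13 to 16, from (S)-linalool).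

Steps most likely to fail:

1. Step 15. Backside displacement at a secondary carbon next to a quaternary centre is slow. Anti elimination toward the ring CH2, a 1,2-methyl shift from the quaternary carbon and participation of the side-chain alkene may outrun substitution once the C–O bond ionises. Fallback: it sets out from 24 and comes back at 25, separating activation from displacement. The axial alcohol 24 would be converted at −78 °C (Tf2O, 2,6-di-tert-butylpyridine, CH2Cl2) into the axial trifluoromethanesulfonate of 24 F1. This would be displaced without warming by a large excess of Bu4NBr in toluene, a non-ionising medium, to give 25.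

2. Step 13. C-Alkylation of the congested tetrasubstituted enolate by an unactivated primary iodide may be slow enough for proton transfer between enolate and product (alkylation at the ring CH2), O-alkylation and loss of HI from the iodide to compete. Fallback: it sets out from 19 and comes back at 23, replacing the alkyl halide by a conjugate acceptor. A Mukaiyama–Michael addition of enol ether 19 to acrolein (BF3·OEt2, CH2Cl2, −78 °C) would give the keto aldehyde 3-[(1S,2S,3R)-1,3-dimethyl-2-[(3S)-3-methyl-3-(triethylsilyloxy)pent-4-en-1-yl]-6-oxo-3-(triethylsilyloxy)cyclohexyl]propanal F2 with the same facial preference. Wittig olefination of its aldehyde with isopropylidenetriphenylphosphorane (from isopropyltriphenylphosphonium iodide and n-BuLi, THF, −78 °C) would then give 23.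

3. Step 7. The exo preference or the face selectivity of the cycloaddition may erode with this trisubstituted diene, and prolonged heating may polymerise the dienophile or desilylate the dienol ether.

**Further compounds**
F1 | step 15 | (1R,2S,3S,4R)-2,4-dimethyl-2-(4-methylpent-3-en-1-yl)-3-[(3S)-3-methyl-3-(triethylsilyloxy)pent-4-en-1-yl]-4-(triethylsilyloxy)cyclohexyl trifluoromethanesulfonate | C=C[C@@](C)(O[Si](CC)(CC)CC)CC[C@H]1[C@](C)(CCC=C(C)C)[C@H](OS(=O)(=O)C(F)(F)F)CC[C@@]1(C)O[Si](CC)(CC)CC
F2 | step 13 | 3-[(1S,2S,3R)-1,3-dimethyl-2-[(3S)-3-methyl-3-(triethylsilyloxy)pent-4-en-1-yl]-6-oxo-3-(triethylsilyloxy)cyclohexyl]propanal | C=C[C@@](C)(O[Si](CC)(CC)CC)CC[C@H]1[C@](C)(CCC=O)C(=O)CC[C@@]1(C)O[Si](CC)(CC)CC
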